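Ring and bridge atoms carry the numbers 1–24 of their order in the target SMILES (C1, C24 acetoxy carbons; O5, O20 ring oxygens; ring A = C4, O5, C6–C10; ring B = C1–C4, C10, C11; atom n of the left half matches atom 25 − n of the right half); β is the face of the angular methyl on C10 or C15, and "AB bicycle" means ring A trans-fused to ring B.
Retrosynthesis: C12–C13 is cut last (olefination, then hydrogenation) into two AB bicycles that differ only at C1/C24 (left: methyl Grignard on a C1 ketone; right: methylenation, epoxidation, hydride) and at C7/C18 (alcohol or ketone); both come from one oxepanone.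
In that oxepanone C4–C8 is re-formed and C4–C10 and C8–C9 are cut: ring A holds C4–O5–C6(Me2)–C7–C8 of a 5-substituted 2,2-dimethylfuran-3(2H)-one, C9/C10 are an isopropenyl group, and the tether C3–C2–C1–C11 is cut at C1–C11 (aldol).
Forward: aldol of a furanone aldehyde builds the chain; irradiation closes ring B and a cyclobutane; SmI2 opens C4–C8 to ring A as an oxepan-3-one; the bicycle is split into two halves, which are joined, acetylated and hydrogenated.
Stereochemistry: C11 (and a temporary C1 carbinol) from an Evans syn aldol with (S)-4-benzyloxazolidin-2-one; C10 from the alkene face used in the photocycloaddition, relayed from C11 through the acetonide-bridged tether; C4 from hydrogen delivery anti to the C10 methyl; C7 by CBS reduction; C1 by equatorial Grignard addition; C24 by epoxidation anti to the axial C15 methyl and hydride opening.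

Key step: step 7

Assumption: step 7 is taken to use the alkene face that leaves the C10 methyl cis to C12; should the other face react, the (R)-oxazolidinone would be used and C11 equilibrated next to a C1 ketone whose C12 oxygen is silylated.

Step 1
Reactants: 1 3-hydroxy-3-methylbutan-2-one; 2 ethyl pent-4-enoate
Product: 4 5-(but-3-en-1-yl)-2,2-dimethylfuran-3(2H)-one, via hydroxy diketone 3 (not isolated)
Conditions: LiN(i-Pr)2 (3.2 equiv), THF, −78 to 0 °C; then 2 M HCl, rt
Reagents that add atoms: none
Why: Claisen condensation of the dianion of the α-hydroxy ketone at its methyl group gives the hydroxy 1,3-diketone, which under acid closes through the tertiary hydroxyl onto the distal carbonyl and dehydrates to the 3(2H)-furanone.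

Step 2
Reactants: 4 5-(but-3-en-1-yl)-2,2-dimethylfuran-3(2H)-one
Product: 5 3-(5,5-dimethyl-4-oxo-4,5-dihydrofuran-2-yl)propanal
Conditions: OsO4 (2 mol %), NaIO4, 2,6-lutidine, dioxane/H2O, rt
Reagents that add atoms: osmium tetroxide, O=[Os](=O)(=O)=O; sodium periodate, [Na+].[O-]I(=O)(=O)=O
Why: Lemieux–Johnson oxidation cleaves the terminal alkene and should spare the electron-poor trisubstituted double bond of the vinylogous ester.

Step 3
Reactants: 6 3-methylbut-2-enoyl chloride; 7 (S)-4-benzyloxazolidin-2-one
Product: 8 (S)-4-benzyl-3-(3-methylbut-2-enoyl)oxazolidin-2-one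
Conditions: n-BuLi, THF, −78 °C; then 6, −78 to 0 °C
Reagents that add atoms: none
Why: N-acylation of the lithiated oxazolidinone with an acid chloride is the standard entry to Evans imides.

Step 4
Reactants: 8 (S)-4-benzyl-3-(3-methylbut-2-enoyl)oxazolidin-2-one; 5 3-(5,5-dimethyl-4-oxo-4,5-dihydrofuran-2-yl)propanal
Product: 9 (S)-4-benzyl-3-[(2S,3R)-5-(5,5-dimethyl-4-oxo-4,5-dihydrofuran-2-yl)-3-hydroxy-2-(prop-1-en-2-yl)pentanoyl]oxazolidin-2-one
Conditions: n-Bu2BOTf, Et3N, CH2Cl2, −78 to 0 °C; 5, −78 to 0 °C; pH 7 buffer, MeOH, H2O2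
Reagents that add atoms: none
Why: The dibutylboron dienolate formed by γ-deprotonation adds to the aldehyde at its α-carbon through a closed chair transition state (deconjugative Evans syn aldol), so the auxiliary sets C11 and the enolate geometry sets the C1 carbinol syn to it, leaving the isopropenyl group on C11.

Step 5
Reactants: 9 the aldol adduct
Product: 10 5-[(3R,4R)-3-hydroxy-4-(hydroxymethyl)-5-methylhex-5-en-1-yl]-2,2-dimethylfuran-3(2H)-one
Conditions: NaBH4, THF/H2O (4:1), 0 °C to rt
Reagents that add atoms: none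
Why: Reductive cleavage of the N-acyloxazolidinone with borohydride in wet THF gives the primary alcohol (C12) and returns the auxiliary, the vinylogous ester carbonyl of the furanone being too electron-rich to be reduced.

Step 6
Reactants: 10 the 1,12-diol
Product: 11 5-{2-[(4R,5R)-2,2-dimethyl-5-(prop-1-en-2-yl)-1,3-dioxan-4-yl]ethyl}-2,2-dimethylfuran-3(2H)-one
Conditions: 2,2-dimethoxypropane, pyridinium p-toluenesulfonate (cat.), CH2Cl2, rt
Reagents that add atoms: 2,2-dimethoxypropane, COC(C)(C)OC
Why: Acid-catalysed transketalisation closes the six-membered acetonide on the syn 1,3-diol, which protects O1 and O12 and fixes the tether carbons C1 and C11 in a ring.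

Step 7
Reactants: 11 the furanone with the acetonide-bridged isopropenyl tether
Product: 12 cyclobutane photoadduct (1R,4R,8R,10S,11R): the 2,2-dimethyloxolan-3-one ring (O5, C6, C7, C8, C4) cis-fused at C4–C8 to the cyclobutane C4–C10–C9–C8, which is cis-fused at C4–C10 to ring B; 10β-methyl; O1,O12-acetonide with O1 and C12 β
Conditions: hν (350 nm, Pyrex), degassed MeCN (5 mM), 20 °C
Reagents that add atoms: none
Why: Proposed new method: excitation of the vinylogous ester and intersystem crossing give the furanone triplet, whose β-carbon C4 bonds to the substituted alkene carbon C10 through the four-atom tether (6-exo closure of ring B through a chair-like array, giving a 1,4-diradical), after which C8–C9 radical recombination closes the cyclobutane; the closest known reactions are intramolecular enone–alkene (2+2) photocycloadditions of cyclic vinylogous esters through four-atom tethers bearing a cyclic acetal, and intermolecular head-to-tail additions of 2,2-dimethylfuran-3(2H)-ones to 1,1-disubstituted alkenes. C4 and C8 follow from the cis fusion that the five-membered ring and the tether impose, so the only free variable is the alkene face, that is C10 relative to C11. The cis-fused acetonide holds C12 equatorial on the forming ring B (isopropenyl axial on the dioxane, side chain equatorial), and the alkene CH2 is expected to take the outer pseudo-equatorial site where it meets C8, which leaves the C10 methyl cis to C12. The step needs straight and not crossed regiochemistry, favoured by the tether length (the crossed mode needs a seven-membered ring) and by the usual bonding of the enone β-carbon to the more substituted alkene carbon. It also needs this facial selectivity, which rests on the conformational argument alone and is the main uncertainty of the route.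

Step 8
Reactants: 12 the cyclobutane photoadduct
Product: 13 AB oxepanone: trans-fused ring A with C7 ketone, 4α-H and 10β-methyl; ring B with the O1,O12-acetonide (O1 β axial, C12 β equatorial)
Conditions: SmI2 (2.5 equiv), MeOH (4 equiv), THF, −78 °C
Reagents that add atoms: none
Why: Proposed new method: electron transfer to the C7 carbonyl gives a ketyl whose strain-driven β-scission should break C4–C8 and not C8–C9, because only that path gives a tertiary α-alkoxy radical (at C4), which is reduced and protonated on the face opposite the C10 methyl to set the trans ring fusion while the samarium enolate gives the C7 ketone on work-up; the closest known reactions are SmI2 ring-opening of cyclobutyl ketones toward the more stabilised radical and tin hydride fragmentation of cyclobutylcarbinyl radicals in photoadducts, and the two-electron loss of the α-oxygen, usual for α-alkoxy ketones, should be outrun by the scission at −78 °C.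

Step 9
Reactants: 13 the AB oxepanone
Product: 14 7α-alcohol (7S) of 13
Conditions: (R)-2-methyl-CBS-oxazaborolidine (0.5 equiv), BH3·SMe2, THF, −30 to 0 °C; MeOH
Reagents that add atoms: none
Why: Corey–Bakshi–Shibata reduction puts the ketone under reagent control, the oxazaborolidine distinguishing the quaternary C6 flank (large) from the C8 methylene (small), so hydride should arrive on the face that gives the 7S alcohol.

Step 10
Reactants: 14 the 7α-alcohol
Product: 15 7α-benzyl ether of 14
Conditions: NaH, BnBr, Bu4NI (cat.), DMF, 0 °C to rt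
Reagents that add atoms: benzyl bromide, BrCc1ccccc1
Why: Williamson etherification under iodide catalysis protects the hindered C7 hydroxyl as an ether that survives every later step and leaves by hydrogenolysis.

Step 11
Reactants: 15 the benzyl ether acetonide
Product: 16 7α-benzyloxy AB bicycle 1β,12-diol (1-OH axial, C12 arm equatorial)
Conditions: AcOH/THF/H2O (3:1:1), 45 °C
Reagents that add atoms: none
Why: Mild aqueous acid hydrolyses the acetonide (ketal hydrolysis) and leaves the benzyl ether and the oxepane untouched.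

Step 12
Reactants: 16 the 1β,12-diol
Product: 17 7α-benzyloxy-12-[(1-phenyl-1H-tetrazol-5-yl)sulfanyl] AB bicycle 1β-ol
Conditions: 1-phenyl-1H-tetrazole-5-thiol, PPh3, diisopropyl azodicarboxylate, THF, 0 °C to rt
Reagents that add atoms: 1-phenyl-1H-tetrazole-5-thiol, Sc1nnnn1-c1ccccc1
Why: The Mitsunobu reaction with the acidic thiol substitutes only the primary hydroxyl, the axial secondary C1 hydroxyl being too hindered to be activated.

Step 13
Reactants: 17 the sulfide alcohol
Product: 18 7α-benzyloxy-12-[(1-phenyl-1H-tetrazol-5-yl)sulfanyl] AB bicycle 1-ketone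
Conditions: Dess–Martin periodinane, CH2Cl2, rt
Reagents that add atoms: none
Why: Dess–Martin oxidation gives the C1 ketone under neutral conditions, so the β-sulfanyl ketone meets no base and C11 keeps its equatorial C12 arm.

Step 14
Reactants: 18 the C1 ketone
Product: 19 7α-benzyloxy-1α-methyl-12-[(1-phenyl-1H-tetrazol-5-yl)sulfanyl] AB bicycle 1β-ol
Conditions: MeMgBr, CeCl3, THF, −78 to −20 °C
Reagents that add atoms: methylmagnesium bromide, C[Mg]Br
Why: The organocerium reagent adds 1,2 to the ketone without enolisation and from the equatorial direction, because the axial path is blocked by the syn-axial C10 methyl, which gives the axial 1β-hydroxyl and the equatorial methyl of the left half.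

Step 15
Reactants: 19 the tertiary alcohol sulfide
Product: 20 7α-benzyloxy-1α-methyl-12-[(1-phenyl-1H-tetrazol-5-yl)sulfonyl] AB bicycle 1β-ol
Conditions: mCPBA (2.5 equiv), NaHCO3, CH2Cl2, 0 °C to rt
Reagents that add atoms: 3-chloroperbenzoic acid, OOC(=O)c1cccc(Cl)c1
Why: Peracid oxidation takes the sulfide to the sulfone needed for the Julia–Kocienski olefination, nothing else in the molecule being oxidisable.

Step 16
Reactants: 20 the hydroxy sulfone
Product: 21 1β-O-trimethylsilyl ether of 20 (left-half partner)
Conditions: Me3SiOTf, 2,6-lutidine, CH2Cl2, −78 to 0 °C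
Reagents that add atoms: trimethylsilyl trifluoromethanesulfonate, C[Si](C)(C)OS(=O)(=O)C(F)(F)F
Why: Silylation with the silyl triflate and a hindered base caps the tertiary hydroxyl, so no alkoxide can attack the tetrazole or quench the sulfonyl carbanion in the coupling.

Step 17
Reactants: 16 the 1β,12-diol (from here numbered as the right half: 24β-hydroxy, 13-hydroxy, 18α-benzyloxy)
Product: 22 18α-benzyloxy-24β-hydroxy AB bicycle 13-pivalate
Conditions: pivaloyl chloride, pyridine, CH2Cl2, 0 °C
Reagents that add atoms: pivaloyl chloride, CC(C)(C)C(=O)Cl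
Why: Acylation with the bulky acid chloride is selective for the primary hydroxyl and gives an ester that tolerates methylenation and epoxidation and is removed by the hydride of step 21.

Step 18
Reactants: 22 the pivalate alcohol
Product: 23 18α-benzyloxy-24-oxo AB bicycle 13-pivalate
Conditions: Dess–Martin periodinane, CH2Cl2, rt
Reagents that add atoms: none
Why: Dess–Martin oxidation gives the C24 ketone without base and so avoids β-elimination of the pivalate.

Step 19
Reactants: 23 the C24 ketone
Product: 24 18α-benzyloxy-24-methylene AB bicycle 13-pivalate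
Conditions: Zn, CH2Br2, TiCl4, THF/CH2Cl2, 0 °C to rt
Reagents that add atoms: dibromomethane, BrCBr
Why: Takai–Lombardo methylenation uses a non-basic titanium–zinc methylene reagent that should convert the hindered, enolisable ketone without epimerising C14 or expelling the β-pivalate, as a Wittig ylide might.

Step 20
Reactants: 24 the exocyclic alkene
Product: 25 24-spiro-epoxide (epoxide oxygen 24α equatorial, CH2 24β axial), 18α-benzyloxy, 13-pivalate
Conditions: mCPBA, NaHCO3, CH2Cl2, 0 °C
Reagents that add atoms: 3-chloroperbenzoic acid, OOC(=O)c1cccc(Cl)c1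
Why: Prilezhaev epoxidation of the exocyclic alkene should occur from the equatorial direction, opposite the syn-axial C15 methyl, which places the oxygen α (equatorial) at C24.

Step 21
Reactants: 25 the spiro-epoxide
Product: 26 18α-benzyloxy-24β-methyl AB bicycle 13,24α-diol
Conditions: LiEt3BH (5 equiv), THF, 0 °C to rt
Reagents that add atoms: none
Why: The borohydride opens the epoxide by SN2 attack at the CH2 terminus, giving the tertiary alcohol with equatorial 24α-oxygen and axial methyl (the epimeric arrangement to that of step 14), and the same reagent cleaves the pivalate.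

Step 22
Reactants: 26 the benzyl ether diol
Product: 27 24β-methyl AB bicycle 13,18α,24α-triol
Conditions: H2 (1 atm), Pd(OH)2 on carbon, EtOAc/EtOH, rt
Reagents that add atoms: none
Why: Hydrogenolysis removes the only benzyl ether of this half and frees the C18 hydroxyl for oxidation together with the primary alcohol.

Step 23
Reactants: 27 the triol
Product: 28 24α-hydroxy-24β-methyl-18-oxo AB bicycle 13-al
Conditions: Dess–Martin periodinane (3 equiv), CH2Cl2, rt
Reagents that add atoms: none
Why: Dess–Martin oxidation converts the primary alcohol to the aldehyde and the secondary C18 alcohol to the ketone in one operation, the tertiary alcohol being inert and the neutral medium sparing C14.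

Step 24
Reactants: 28 the hydroxy keto aldehyde
Product: 29 24α-O-trimethylsilyl ether of 28 (right-half partner)
Conditions: N-(trimethylsilyl)imidazole, CH2Cl2, rt
Reagents that add atoms: N-(trimethylsilyl)imidazole, C[Si](C)(C)n1ccnc1
Why: The silylimidazole silylates the tertiary hydroxyl without enolising the aldehyde or ketone, which removes the acidic proton and the retro-aldol pathway before the basic coupling.

Step 25
Reactants: 21 the left-half sulfone; 29 the right-half aldehyde
Product: 31 (12E)-alkene 1β,24α-diol: the two AB bicycles joined by C12=C13, with 7α-benzyloxy, 18-ketone, 1α- and 24β-methyl, via bis-silyl ether 30 (not isolated)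
Conditions: KN(SiMe3)2, DME, −78 °C; 29, −78 °C to rt; then 1 M HCl, THF, 0 °C
Reagents that add atoms: none
Why: In the Julia–Kocienski olefination the sulfonyl carbanion adds to the aldehyde faster than to the hindered ketone, Smiles rearrangement with loss of SO2 and the tetrazolate gives the C12=C13 alkene (its geometry is irrelevant since it is hydrogenated), and the acidic work-up cleaves both tertiary silyl ethers.

Step 26
Reactants: 31 the alkene diol
Product: 32 1β,24α-diacetate of 31
Conditions: Ac2O (20 equiv), 4-(dimethylamino)pyridine (2 equiv), Et3N, CH2Cl2, 40 °C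
Reagents that add atoms: acetic anhydride, CC(=O)OC(C)=O
Why: Nucleophilic catalysis by the aminopyridine acetylates the two tertiary alcohols, the only free hydroxyls (O7 is still benzylated), the hindered axial C1 hydroxyl accounting for the excess reagent and warming.

Step 27
Reactants: 32 the diacetate
Product: 33 CNP0298533.1
Conditions: H2 (4 atm), Pd(OH)2 on carbon, EtOAc/EtOH, rt
Reagents that add atoms: none
Why: Catalytic hydrogenation saturates the disubstituted alkene and hydrogenolysis in the same operation removes the C7 benzyl ether, the ketone and the tertiary acetates being stable to palladium under hydrogen.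

Compound list
1 | 3-hydroxy-3-methylbutan-2-one | CC(=O)C(C)(C)O | starting material
2 | ethyl pent-4-enoate | C=CCCC(=O)OCC | starting material
3 | 2-hydroxy-2-methylnon-8-ene-3,5-dione (hydroxy diketone) | CC(C)(O)C(=O)CC(=O)CCC=C | intermediate
4 | 5-(but-3-en-1-yl)-2,2-dimethylfuran-3(2H)-one | CC1(C)OC(CCC=C)=CC1=O | intermediate
5 | 3-(5,5-dimethyl-4-oxo-4,5-dihydrofuran-2-yl)propanal | CC1(C)OC(CCC=O)=CC1=O | intermediate
6 | 3-methylbut-2-enoyl chloride | CC(C)=CC(=O)Cl | starting material
7 | (S)-4-benzyloxazolidin-2-one | O=C1OC[C@H](Cc2ccccc2)N1 | starting material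
8 | (S)-4-benzyl-3-(3-methylbut-2-enoyl)oxazolidin-2-one | CC(C)=CC(=O)N1[C@@H](Cc2ccccc2)COC1=O | intermediate
9 | (S)-4-benzyl-3-[(2S,3R)-5-(5,5-dimethyl-4-oxo-4,5-dihydrofuran-2-yl)-3-hydroxy-2-(prop-1-en-2-yl)pentanoyl]oxazolidin-2-one | CC(=C)[C@@H]([C@H](O)CCC1=CC(=O)C(C)(C)O1)C(=O)N1[C@@H](Cc2ccccc2)COC1=O | intermediate
10 | 5-[(3R,4R)-3-hydroxy-4-(hydroxymethyl)-5-methylhex-5-en-1-yl]-2,2-dimethylfuran-3(2H)-one | CC(=C)[C@H](CO)[C@H](O)CCC1=CC(=O)C(C)(C)O1 | intermediate
11 | 5-{2-[(4R,5R)-2,2-dimethyl-5-(prop-1-en-2-yl)-1,3-dioxan-4-yl]ethyl}-2,2-dimethylfuran-3(2H)-one | CC1(C)OC[C@@H](C(C)=C)[C@@H](CCC2=CC(=O)C(C)(C)O2)O1 | intermediate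
12 | cyclobutane photoadduct (1R,4R,8R,10S,11R), 10β-methyl, O1,O12-acetonide | CC1(C)O[C@@]23CC[C@H]4OC(C)(C)OC[C@H]4[C@]2(C)C[C@H]3C1=O | intermediate
13 | AB oxepanone (C7 ketone, 4α-H, 10β-methyl, O1,O12-acetonide) | CC1(C)O[C@H]2CC[C@H]3OC(C)(C)OC[C@H]3[C@]2(C)CCC1=O | intermediate
14 | 7α-alcohol (7S) of 13 | CC1(C)O[C@H]2CC[C@H]3OC(C)(C)OC[C@H]3[C@]2(C)CC[C@@H]1O | intermediate
15 | 7α-benzyl ether of 14 | CC1(C)O[C@H]2CC[C@H]3OC(C)(C)OC[C@H]3[C@]2(C)CC[C@@H]1OCc1ccccc1 | intermediate
16 | 7α-benzyloxy AB bicycle 1β,12-diol | CC1(C)O[C@H]2CC[C@@H](O)[C@@H](CO)[C@]2(C)CC[C@@H]1OCc1ccccc1 | intermediate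
17 | 7α-benzyloxy-12-[(1-phenyl-1H-tetrazol-5-yl)sulfanyl] AB bicycle 1β-ol | CC1(C)O[C@H]2CC[C@@H](O)[C@@H](CSc3nnnn3-c3ccccc3)[C@]2(C)CC[C@@H]1OCc1ccccc1 | intermediate
18 | 7α-benzyloxy-12-[(1-phenyl-1H-tetrazol-5-yl)sulfanyl] AB bicycle 1-ketone | CC1(C)O[C@H]2CCC(=O)[C@@H](CSc3nnnn3-c3ccccc3)[C@]2(C)CC[C@@H]1OCc1ccccc1 | intermediate
19 | 7α-benzyloxy-1α-methyl-12-[(1-phenyl-1H-tetrazol-5-yl)sulfanyl] AB bicycle 1β-ol | CC1(C)O[C@H]2CC[C@@](C)(O)[C@@H](CSc3nnnn3-c3ccccc3)[C@]2(C)CC[C@@H]1OCc1ccccc1 | intermediate
20 | 7α-benzyloxy-1α-methyl-12-[(1-phenyl-1H-tetrazol-5-yl)sulfonyl] AB bicycle 1β-ol | CC1(C)O[C@H]2CC[C@@](C)(O)[C@@H](CS(=O)(=O)c3nnnn3-c3ccccc3)[C@]2(C)CC[C@@H]1OCc1ccccc1 | intermediate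
21 | 1β-O-trimethylsilyl ether of 20 | CC1(C)O[C@H]2CC[C@@](C)(O[Si](C)(C)C)[C@@H](CS(=O)(=O)c3nnnn3-c3ccccc3)[C@]2(C)CC[C@@H]1OCc1ccccc1 | intermediate
22 | 18α-benzyloxy-24β-hydroxy AB bicycle 13-pivalate | CC1(C)O[C@H]2CC[C@@H](O)[C@@H](COC(=O)C(C)(C)C)[C@]2(C)CC[C@@H]1OCc1ccccc1 | intermediate
23 | 18α-benzyloxy-24-oxo AB bicycle 13-pivalate | CC1(C)O[C@H]2CCC(=O)[C@@H](COC(=O)C(C)(C)C)[C@]2(C)CC[C@@H]1OCc1ccccc1 | intermediate
24 | 18α-benzyloxy-24-methylene AB bicycle 13-pivalate | CC1(C)O[C@H]2CCC(=C)[C@@H](COC(=O)C(C)(C)C)[C@]2(C)CC[C@@H]1OCc1ccccc1 | intermediate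
25 | 24-spiro-epoxide (oxygen 24α), 18α-benzyloxy, 13-pivalate | CC1(C)O[C@H]2CC[C@@]3(CO3)[C@@H](COC(=O)C(C)(C)C)[C@]2(C)CC[C@@H]1OCc1ccccc1 | intermediate
26 | 18α-benzyloxy-24β-methyl AB bicycle 13,24α-diol | CC1(C)O[C@H]2CC[C@](C)(O)[C@@H](CO)[C@]2(C)CC[C@@H]1OCc1ccccc1 | intermediate
27 | 24β-methyl AB bicycle 13,18α,24α-triol | CC1(C)O[C@H]2CC[C@](C)(O)[C@@H](CO)[C@]2(C)CC[C@@H]1O | intermediate
28 | 24α-hydroxy-24β-methyl-18-oxo AB bicycle 13-al | CC1(C)O[C@H]2CC[C@](C)(O)[C@@H](C=O)[C@]2(C)CCC1=O | intermediate
29 | 24α-O-trimethylsilyl ether of 28 | CC1(C)O[C@H]2CC[C@](C)(O[Si](C)(C)C)[C@@H](C=O)[C@]2(C)CCC1=O | intermediate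
30 | (12E)-alkene 1β,24α-bis(trimethylsilyl) ether, 7α-benzyloxy, 18-ketone | CC1(C)O[C@H]2CC[C@@](C)(O[Si](C)(C)C)[C@@H](/C=C/[C@@H]3[C@@](C)(O[Si](C)(C)C)CC[C@@H]4OC(C)(C)C(=O)CC[C@@]34C)[C@]2(C)CC[C@@H]1OCc1ccccc1 | intermediate
31 | (12E)-alkene 1β,24α-diol, 7α-benzyloxy, 18-ketone | CC1(C)O[C@H]2CC[C@@](C)(O)[C@@H](/C=C/[C@@H]3[C@@](C)(O)CC[C@@H]4OC(C)(C)C(=O)CC[C@@]34C)[C@]2(C)CC[C@@H]1OCc1ccccc1 | intermediate
32 | 1β,24α-diacetate of 31 | CC1(C)O[C@H]2CC[C@@](C)(OC(C)=O)[C@@H](/C=C/[C@@H]3[C@@](C)(OC(C)=O)CC[C@@H]4OC(C)(C)C(=O)CC[C@@]34C)[C@]2(C)CC[C@@H]1OCc1ccccc1 | intermediate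
33 | CNP0298533.1 | CC(=O)O[C@]1(C)CC[C@@H]2OC(C)(C)[C@@H](O)CC[C@@]2(C)[C@@H]1CC[C@H]1[C@]2(C)CCC(=O)C(C)(C)O[C@H]2CC[C@]1(C)OC(C)=O | target

Total step count: 27. Longest linear sequence: 21 steps (steps 1, 2, 4–11, 17–27).

Steps most likely to fail

Step 7. The triplet diradical may close in the crossed sense (C4 to C9), revert to 11, or use the other alkene face, so that ring B forms inefficiently or with the C10 methyl on the wrong side. The fallback makes the two bonds and ring B in separate known operations, setting out from 5 and 7 and returning at 12. Aldehyde 5 is protected (HC(OMe)3, pyridinium p-toluenesulfonate, MeOH) as 5-(3,3-dimethoxypropyl)-2,2-dimethylfuran-3(2H)-one F1, and 7 is acylated with the pivaloyl mixed anhydride of 3-methylbut-3-enoic acid to (S)-4-benzyl-3-(3-methylbut-3-enoyl)oxazolidin-2-one F2. Intermolecular head-to-tail (2+2) photocycloaddition of F1 with excess F2 at 350 nm, the established mode of 2,2-dimethylfuran-3(2H)-ones with 1,1-disubstituted alkenes, should join C4 to C10 and C8 to C9. The auxiliary makes the adducts diastereomeric, and the isomer with the imide arm cis to the C4 side chain and the ring configuration of 12, the cyclobutane acetal F3, is separated by chromatography. Aqueous acid gives the cyclobutane aldehyde F4, and an intramolecular Evans aldol reaction (n-Bu2BOTf, i-Pr2NEt) closes ring B between C1 and C11 to the tetracyclic hydroxy imide F5. LiOH/H2O2 removes the auxiliary to give the hydroxy acid F6, BH3·THF reduces the acid in the presence of the ketone to the keto diol F7, and 2,2-dimethoxypropane with acid catalyst returns 12.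

Step 8. The samarium ketyl may expel the ring oxygen at C6, open the outer cyclobutane bond C8–C9, or be reduced further to the alcohol. The fallback cleaves C4–C8 by the known tin hydride fragmentation of a cyclobutylcarbinyl radical, which involves no ketyl; it sets out from 12 and returns at 14. NaBH4 reduces 12 to the photoadduct alcohol F8, and NaH, CS2 and MeI give the xanthate F9. Bu3SnH with azobisisobutyronitrile in refluxing benzene generates the C7 radical, which should open toward the tertiary α-alkoxy C4 radical and, after hydrogen transfer anti to the C10 methyl, give the oxepene F10 (C7=C8). Epoxidation with mCPBA on the face opposite the C10 methyl gives the 7α,8α-epoxide F11, and LiEt3BH opens it at the less hindered C8 to give 14 directly, so step 9 is not needed.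

Step 25. The two β-branched partners may fail to combine, the hindered tetrazolyl sulfonyl carbanion deprotonating the aldehyde or ketone or adding reversibly without going on to the Smiles rearrangement. The fallback is a stepwise Julia–Lythgoe olefination with a smaller phenylsulfonyl carbanion whose adduct is trapped irreversibly; it sets out from 16 and 29 and returns at 30. PhSSPh/Bu3P converts the primary alcohol of 16 into the phenyl sulfide diol F12; Dess–Martin oxidation gives the sulfide ketone F13, MeMgBr/CeCl3 the sulfide tertiary alcohol F14, mCPBA the phenyl sulfone F15 and Me3SiOTf/2,6-lutidine the silylated phenyl sulfone F16. Its lithio derivative (n-BuLi, THF, −78 °C) is added to 29 and the alkoxide is trapped with Ac2O as the β-acetoxy sulfone F17 (isomers at C12 and C13). Reductive elimination with Na/Hg (Na2HPO4, MeOH, −20 °C) gives 30, which is desilylated to 31 as in step 25.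

Further compounds
F1 | step 7 | 5-(3,3-dimethoxypropyl)-2,2-dimethylfuran-3(2H)-one | COC(CCC1=CC(=O)C(C)(C)O1)OC
F2 | step 7 | (S)-4-benzyl-3-(3-methylbut-3-enoyl)oxazolidin-2-one | CC(=C)CC(=O)N1[C@@H](Cc2ccccc2)COC1=O
F3 | step 7 | cyclobutane acetal (intermolecular head-to-tail photoadduct) | CC1(C)O[C@@]2(CCC(OC)OC)[C@](C)(CC(=O)N3[C@@H](Cc4ccccc4)COC3=O)C[C@H]2C1=O
F4 | step 7 | cyclobutane aldehyde | CC1(C)O[C@@]2(CCC=O)[C@](C)(CC(=O)N3[C@@H](Cc4ccccc4)COC3=O)C[C@H]2C1=O
F5 | step 7 | tetracyclic hydroxy imide (ring B closed) | CC1(C)O[C@@]23CC[C@@H](O)[C@@H](C(=O)N4[C@@H](Cc5ccccc5)COC4=O)[C@]2(C)C[C@H]3C1=O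
F6 | step 7 | tetracyclic hydroxy acid | CC1(C)O[C@@]23CC[C@@H](O)[C@@H](C(=O)O)[C@]2(C)C[C@H]3C1=O
F7 | step 7 | tetracyclic keto diol | CC1(C)O[C@@]23CC[C@@H](O)[C@@H](CO)[C@]2(C)C[C@H]3C1=O
F8 | step 8 | photoadduct alcohol (C7 carbinol, both epimers) | CC1(C)O[C@@]23CC[C@H]4OC(C)(C)OC[C@H]4[C@]2(C)C[C@H]3C1O
F9 | step 8 | S-methyl xanthate of F8 | CC1(C)O[C@@]23CC[C@H]4OC(C)(C)OC[C@H]4[C@]2(C)C[C@H]3C1OC(=S)SC
F10 | step 8 | oxepene (C7=C8) with O1,O12-acetonide | CC1(C)O[C@H]2CC[C@H]3OC(C)(C)OC[C@H]3[C@]2(C)CC=C1
F11 | step 8 | 7α,8α-epoxide of F10 | CC1(C)O[C@H]2CC[C@H]3OC(C)(C)OC[C@H]3[C@]2(C)C[C@@H]4O[C@H]14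
F12 | step 25 | 7α-benzyloxy-12-(phenylsulfanyl) AB bicycle 1β-ol | CC1(C)O[C@H]2CC[C@@H](O)[C@@H](CSc3ccccc3)[C@]2(C)CC[C@@H]1OCc1ccccc1
F13 | step 25 | 7α-benzyloxy-12-(phenylsulfanyl) AB bicycle 1-ketone | CC1(C)O[C@H]2CCC(=O)[C@@H](CSc3ccccc3)[C@]2(C)CC[C@@H]1OCc1ccccc1
F14 | step 25 | 7α-benzyloxy-1α-methyl-12-(phenylsulfanyl) AB bicycle 1β-ol | CC1(C)O[C@H]2CC[C@@](C)(O)[C@@H](CSc3ccccc3)[C@]2(C)CC[C@@H]1OCc1ccccc1
F15 | step 25 | 7α-benzyloxy-1α-methyl-12-(phenylsulfonyl) AB bicycle 1β-ol | CC1(C)O[C@H]2CC[C@@](C)(O)[C@@H](CS(=O)(=O)c3ccccc3)[C@]2(C)CC[C@@H]1OCc1ccccc1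
F16 | step 25 | 1β-O-trimethylsilyl ether of F15 | CC1(C)O[C@H]2CC[C@@](C)(O[Si](C)(C)C)[C@@H](CS(=O)(=O)c3ccccc3)[C@]2(C)CC[C@@H]1OCc1ccccc1
F17 | step 25 | β-acetoxy sulfone adduct (C12 sulfone, C13 acetate, isomer mixture) | CC1(C)O[C@H]2CC[C@@](C)(O[Si](C)(C)C)[C@@H](C(C(OC(C)=O)[C@@H]3[C@@](C)(O[Si](C)(C)C)CC[C@@H]4OC(C)(C)C(=O)CC[C@@]34C)S(=O)(=O)c3ccccc3)[C@]2(C)CC[C@@H]1OCc1ccccc1
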